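The easy step is a count. Write P for target and A for starting material, both in percent of the starting material charged, and follow P − A.

in all of them: starting material 0.80 M

| charge | reagent | free catalyst | remark | time |
|---|---|---|---|---|
| eta | 0.70 equiv | 0.5 mol% | the very flask that is asked about, followed so far |  |
| theta | 0.70 equiv | 0.25 mol% | run made earlier |  |
| flask | 0.700 equiv | 0.5 mol% |  | 8.0 d |

- eta (time / h: target / %, starting material / %): 6.00: 9.5, 85.5; 20.0: 29.6, 56.0; 30.0: 36.8, 41.4; 50.0: 45.4, 19.4; 72.0: 47.4, 10.3; 96.0: 45.2, 6.1; 120: 44.1, 3.2
- theta (time / h: target / %, starting material / %): 1.50: 2.5, 100.5; 4.00: 3.5, 99.0; 8.00: 8.0, 89.2; 12.0: 10.9, 87.0; 15.0: 11.2, 83.5; 20.0: 14.5, 74.7; 30.0: 22.5, 62.8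

(standard deviation of a reading: 1 percentage point)

- target that was removed still counts
- additions bring no volume worth counting

- maple: at 8.0 d add free catalyst, 100 % of the amount charged, then wait 8.0 d
- cedar: at 8.0 d add reagent, 50.0 % of the amount charged, then wait 8.0 d
- ash: at 8.0 d take out 90 % of the target then present, then wait 8.0 d
- elm: change nothing and wait 8.0 d more

1. target, in percent of the starting material first charged, at 8.0 d
2. what to do for the largest gain in target; "none" if nothing gains more than 2 percentage points (maple / cedar / ash / elm / none)
3. target present, with what was taken out counted in, in percent of the starting material first charged, after maple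
4. target present, with what was taken out counted in, in percent of the starting material first charged, after cedar

1. Main step alone. Assume that one starting material and one reagent give one target, with the catalyst returned. Reagent at 0.700 equiv is then the limiting reagent, and target could reach 70.0 %. Each turnover raises P − A by two units. The eta readings instead show 47.4 % after 72.0 h.

2. Add one loss. At 120 h, eta has lost 52.7 % from P and A together. Take this as starting material + target → side product, which holds two units of the charge. That step lowers P and A equally and leaves P − A unchanged. The end value is 40.0 %: the reagent gap G, target minus starting material once the reagent is used, equal to twice the equivalents less one. Eta reads 37 percentage points, 39 points and 41 points at 72.0 h, 96.0 h and 120 h, and the last reading stands within the scatter of G.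

3. The rest. The asked flask is eta followed further, so this reckoning takes P = G + A, assuming the reagent is used by then. Catalyst forms can hold up to 0.5 mol% of the charge, against a scatter of 1 point. Eta's A reads 6.1 %, then 3.2 %, so this reckoning puts target at 8.0 d between 40.0 % and 43.2 %.

4. The options. Added reagent can turn the remaining A into target, and that A, which reads 6.1 % at 96.0 h and 3.2 % at 120 h, is expected below the margin of 2 points by 8.0 d. Added catalyst brings no reagent, so G stays. Waiting and taking out target bring no reagent either, so this reckoning expects no gain from them. This reckoning chooses none, with maple near the present target and cedar slightly above it.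

5. The forecast gave 33.5 %, none, 14.5 % and 14.5 %, saying “With nothing left to convert, more catalyst or reagent gains nothing”.

6. The flask gives 42.4 %, none, 41.2 % after maple and 44.3 % after cedar.

    catalyst intermediate C → released group + catalyst intermediate D (k = 2.30 min⁻¹)
    reagent + catalyst intermediate A → catalyst intermediate B (k = 0.390 M⁻¹ min⁻¹)
    starting material + target → side product (k = 5.60 × 10⁻⁴ M⁻¹ min⁻¹)
    catalyst intermediate B ⇌ catalyst intermediate C (K = 0.600, k = 0.230 min⁻¹)
    starting material + free catalyst → catalyst intermediate A (k = 0.360 M⁻¹ min⁻¹)
    catalyst intermediate D → free catalyst + target (k = 29.0 min⁻¹)

At 19.1 h, target in the flask is made 3.20 times as fast as it is used up. By 192 h, reagent stands at 0 %, and P − A stands at 40 points against G of 40.0 %.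

For the neighbour flask with 0.170 equiv, G is −66.0 %, so starting material should end that far above target. At 192 h, that neighbour holds 66 % starting material and 0.594 % target.

All runs were computed on assumed constants; the scatter is artificial.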